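**Plan**
- Retrosynthetic cuts, in order: the two MOM acetals; the pyran C3=C4 bond, opened to a dialdehyde (ring-A formyl carbon = C4, aldehyde carbon of a 2-aryloxy-2-methylpropanal = C3); the aryl–C2(benzofuran) bond (triflate + boronate); the O1–C2 ether bond; the C6–prenyl bond on 2,4,6-trihydroxybenzaldehyde.
- Forward: ring A is 2,4,6-trihydroxybenzaldehyde. After C-prenylation its formyl group tells the three hydroxyls apart (para OH to MOM, open chelated OH to O–CMe2CO2Et, prenyl-flanked chelated OH to triflate) and later becomes C4.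
- The benzofuran (rings C and D, from benzofuran-6-ol) is joined by Suzuki coupling; pyran ring B is closed last on the complete skeleton, then both phenols are freed.
- Enabling feature: C3 and C4 of ring B are both CH; C4 sits on aromatic C4a ortho to O1, and C3 sits on the quaternary C2 (gem-dimethyl). Each can therefore be a non-enolisable aldehyde carbon, and the two electrophilic carbons are united by ketyl radical coupling on low-valent titanium.
- Stereochemistry: the target has no stereocentre; the only stereo-element, the cis C3=C4 alkene, is fixed by the six-membered ring.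

Key step: step 10

Remark: benzofuran-6-ol is taken as a purchasable building block; chromene numbering (O1, C2 … C8a) is used for the atoms of rings A and B.

**Step 1**
Reactants: 1 2,4,6-trihydroxybenzaldehyde; 2 prenyl bromide
Product: 3 2,4,6-trihydroxy-3-(3-methylbut-2-en-1-yl)benzaldehyde
Conditions: 2 (1.0 equiv), 10% aq. KOH, 0 °C to rt; then 1 M HCl
Reagents that add atoms: prenyl bromide 2, CC(C)=CCBr
Why: C-allylation of a phloroglucinol-type phenolate: in water the phenoxide oxygens are solvated, so the soft allylic bromide is attacked by ring carbon, and because C3 and C5 of 1 are equivalent only one mono-C-prenyl isomer can form with one equivalent of 2.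

**Step 2**
Reactants: 3 2,4,6-trihydroxy-3-(3-methylbut-2-en-1-yl)benzaldehyde; 4 chloromethyl methyl ether (MOMCl)
Product: 5 2,6-dihydroxy-4-(methoxymethoxy)-3-(3-methylbut-2-en-1-yl)benzaldehyde
Conditions: MOMCl (1.05 equiv), K2CO3, acetone, 0 °C to rt
Reagents that add atoms: chloromethyl methyl ether 4, COCCl
Why: Williamson-type O-alkylation (MOM acetal formation): the 4-hydroxyl is the only one not held in a hydrogen bond to the formyl oxygen and is the most acidic (para to CHO), so one equivalent of MOMCl should go there.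

**Step 3**
Reactants: 5 2,6-dihydroxy-4-(methoxymethoxy)-3-(3-methylbut-2-en-1-yl)benzaldehyde; 6 ethyl 2-bromo-2-methylpropanoate
Product: 7 ethyl 2-[2-formyl-3-hydroxy-5-(methoxymethoxy)-4-(3-methylbut-2-en-1-yl)phenoxy]-2-methylpropanoate
Conditions: 6 (1.5 equiv), K2CO3, DMF, 70 °C
Reagents that add atoms: ethyl 2-bromo-2-methylpropanoate 6, CCOC(=O)C(C)(C)Br
Why: Williamson etherification with an α-bromoisobutyrate (fibrate-type alkylation), a displacement made possible at the tertiary carbon by the adjacent ester carbonyl; of the two chelated hydroxyls the bulky electrophile should take O6, flanked only by H, rather than O2, which is buttressed by the prenyl group.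

**Step 4**
Reactants: 7 ethyl 2-[2-formyl-3-hydroxy-5-(methoxymethoxy)-4-(3-methylbut-2-en-1-yl)phenoxy]-2-methylpropanoate; 8 trifluoromethanesulfonic anhydride
Product: 9 ethyl 2-[2-formyl-5-(methoxymethoxy)-4-(3-methylbut-2-en-1-yl)-3-(trifluoromethylsulfonyloxy)phenoxy]-2-methylpropanoate
Conditions: Tf2O, pyridine, CH2Cl2, 0 °C
Reagents that add atoms: trifluoromethanesulfonic anhydride 8, O=S(=O)(OS(=O)(=O)C(F)(F)F)C(F)(F)F
Why: O-sulfonylation of the only remaining phenol with triflic anhydride and pyridine turns the prenyl-flanked oxygen into a leaving group for cross-coupling; 7 has no other nucleophilic site.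

**Step 5**
Reactants: 10 1-benzofuran-6-ol; 4 chloromethyl methyl ether (MOMCl)
Product: 11 6-(methoxymethoxy)-1-benzofuran
Conditions: MOMCl, K2CO3, acetone, rt
Reagents that add atoms: chloromethyl methyl ether 4, COCCl
Why: Williamson-type MOM protection of a simple phenol, chosen so that both phenolic oxygens of the target are freed in one final operation.

**Step 6**
Reactants: 11 6-(methoxymethoxy)-1-benzofuran; 12 bis(pinacolato)diboron
Product: 13 2-[6-(methoxymethoxy)-1-benzofuran-2-yl]-4,4,5,5-tetramethyl-1,3,2-dioxaborolane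
Conditions: B2pin2 (1.0 equiv), [Ir(OMe)(cod)]2 (cat.), 4,4'-di-tert-butyl-2,2'-bipyridine (cat.), THF, rt
Reagents that add atoms: bis(pinacolato)diboron 12, CC1(C)OB(OC1(C)C)B1OC(C)(C)C(C)(C)O1
Why: Iridium-catalysed aromatic C–H borylation goes to the most acidic, sterically open heteroaryl C–H, here C2 of the furan ring next to the ring oxygen, and tolerates the acetal.

**Step 7**
Reactants: 9 ethyl 2-[2-formyl-5-(methoxymethoxy)-4-(3-methylbut-2-en-1-yl)-3-(trifluoromethylsulfonyloxy)phenoxy]-2-methylpropanoate; 13 2-[6-(methoxymethoxy)-1-benzofuran-2-yl]-4,4,5,5-tetramethyl-1,3,2-dioxaborolane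
Product: 14 ethyl 2-{2-formyl-5-(methoxymethoxy)-3-[6-(methoxymethoxy)-1-benzofuran-2-yl]-4-(3-methylbut-2-en-1-yl)phenoxy}-2-methylpropanoate
Conditions: Pd(OAc)2 (cat.), SPhos (cat.), K3PO4, THF/H2O, 50 °C
Reagents that add atoms: boronate 13, COCOc1ccc2cc(B3OC(C)(C)C(C)(C)O3)oc2c1
Why: Suzuki–Miyaura cross-coupling: oxidative addition of zerovalent palladium into the triflate is helped by the ortho formyl group, the bulky electron-rich biarylphosphine allows transmetalation and reductive elimination at the di-ortho-substituted carbon faster than protodeboronation of 13, and the aryl aldehyde and the hindered ester tolerate phosphate.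

**Step 8**
Reactants: 14 ethyl 2-{2-formyl-5-(methoxymethoxy)-3-[6-(methoxymethoxy)-1-benzofuran-2-yl]-4-(3-methylbut-2-en-1-yl)phenoxy}-2-methylpropanoate
Product: 15 2-{2-(hydroxymethyl)-5-(methoxymethoxy)-3-[6-(methoxymethoxy)-1-benzofuran-2-yl]-4-(3-methylbut-2-en-1-yl)phenoxy}-2-methylpropan-1-ol
Conditions: LiAlH4, THF, 0 °C; aqueous work-up
Reagents that add atoms: none
Why: Hydride reduction with LiAlH4 takes the aryl aldehyde and the ester to the two primary alcohols in one operation, so that both carbons can then be raised to the aldehyde level together; acetals, alkene and benzofuran are inert to hydride.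

**Step 9**
Reactants: 15 2-{2-(hydroxymethyl)-5-(methoxymethoxy)-3-[6-(methoxymethoxy)-1-benzofuran-2-yl]-4-(3-methylbut-2-en-1-yl)phenoxy}-2-methylpropan-1-ol
Product: 16 2-{2-formyl-5-(methoxymethoxy)-3-[6-(methoxymethoxy)-1-benzofuran-2-yl]-4-(3-methylbut-2-en-1-yl)phenoxy}-2-methylpropanal
Conditions: Dess–Martin periodinane (2.5 equiv), CH2Cl2, rt
Reagents that add atoms: none
Why: Dess–Martin oxidation converts the benzylic and the neopentyl-type primary alcohol to aldehydes under near-neutral conditions without over-oxidation; the aliphatic aldehyde has no α-hydrogen and cannot enolise.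

**Step 10**
Reactants: 16 2-{2-formyl-5-(methoxymethoxy)-3-[6-(methoxymethoxy)-1-benzofuran-2-yl]-4-(3-methylbut-2-en-1-yl)phenoxy}-2-methylpropanal
Product: 18 6-(methoxymethoxy)-2-[7-(methoxymethoxy)-2,2-dimethyl-6-(3-methylbut-2-en-1-yl)-2H-chromen-5-yl]-1-benzofuran, via titanium pinacolate 17 (not isolated)
Conditions: TiCl4, Zn dust, pyridine, THF, reflux; 16 added slowly by syringe pump (high dilution); aq. K2CO3 work-up
Reagents that add atoms: none
Why: Low-valent titanium (from TiCl4 and Zn) transfers one electron to each formyl group, and the two ketyl radical anions, both on carbons that are electrophilic in 16, combine on titanium to form the C3–C4 bond of pinacolate 17, which gives up both oxygens to titanium at reflux and leaves the C3=C4 alkene. The closest known reaction type is the intramolecular McMurry coupling of dialdehydes and keto-aldehydes to cycloalkenes and benzo-fused oxygen heterocycles. Pyran ring B closes in a 6-exo-trig mode (ketyl carbon C4 onto carbonyl carbon C3, the C=O bond staying outside the ring). No stereocentre survives: the two carbinol centres of 17 are erased on deoxygenation and the ring allows only the cis alkene. The step needs intramolecular coupling to beat intermolecular coupling, simple reduction and loss of aryloxide; the ortho placement of formyl and ether oxygen on ring A and the gem-dimethyl group at C2 hold the two carbonyls close, slow addition keeps the concentration low, and pyridine buffers the Lewis-acidic chlorides so that the MOM acetals, the prenyl alkene and the benzofuran should pass untouched.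

**Step 11**
Reactants: 18 6-(methoxymethoxy)-2-[7-(methoxymethoxy)-2,2-dimethyl-6-(3-methylbut-2-en-1-yl)-2H-chromen-5-yl]-1-benzofuran
Product: 19 cathafuran C
Conditions: 3 M aq. HCl, MeOH, 50 °C, short reaction time
Reagents that add atoms: none
Why: Acid-catalysed acetal exchange with methanol (MOM cleavage) frees both phenols; mild acid and short contact are chosen so that the ortho-prenylphenol is unmasked before it can cyclise to a chroman.

**Compound list**
1 | 2,4,6-trihydroxybenzaldehyde | O=Cc1c(O)cc(O)cc1O | starting material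
2 | prenyl bromide (1-bromo-3-methylbut-2-ene) | CC(C)=CCBr | starting material
3 | 2,4,6-trihydroxy-3-(3-methylbut-2-en-1-yl)benzaldehyde | CC(C)=CCc1c(O)cc(O)c(C=O)c1O | intermediate
4 | chloromethyl methyl ether (MOMCl) | COCCl | starting material
5 | 2,6-dihydroxy-4-(methoxymethoxy)-3-(3-methylbut-2-en-1-yl)benzaldehyde | CC(C)=CCc1c(OCOC)cc(O)c(C=O)c1O | intermediate
6 | ethyl 2-bromo-2-methylpropanoate | CCOC(=O)C(C)(C)Br | starting material
7 | ethyl 2-[2-formyl-3-hydroxy-5-(methoxymethoxy)-4-(3-methylbut-2-en-1-yl)phenoxy]-2-methylpropanoate | CCOC(=O)C(C)(C)Oc1cc(OCOC)c(CC=C(C)C)c(O)c1C=O | intermediate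
8 | trifluoromethanesulfonic anhydride | O=S(=O)(OS(=O)(=O)C(F)(F)F)C(F)(F)F | starting material
9 | ethyl 2-[2-formyl-5-(methoxymethoxy)-4-(3-methylbut-2-en-1-yl)-3-(trifluoromethylsulfonyloxy)phenoxy]-2-methylpropanoate | CCOC(=O)C(C)(C)Oc1cc(OCOC)c(CC=C(C)C)c(OS(=O)(=O)C(F)(F)F)c1C=O | intermediate
10 | 1-benzofuran-6-ol | Oc1ccc2ccoc2c1 | starting material
11 | 6-(methoxymethoxy)-1-benzofuran | COCOc1ccc2ccoc2c1 | intermediate
12 | bis(pinacolato)diboron | CC1(C)OB(OC1(C)C)B1OC(C)(C)C(C)(C)O1 | starting material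
13 | 2-[6-(methoxymethoxy)-1-benzofuran-2-yl]-4,4,5,5-tetramethyl-1,3,2-dioxaborolane | COCOc1ccc2cc(B3OC(C)(C)C(C)(C)O3)oc2c1 | intermediate
14 | ethyl 2-{2-formyl-5-(methoxymethoxy)-3-[6-(methoxymethoxy)-1-benzofuran-2-yl]-4-(3-methylbut-2-en-1-yl)phenoxy}-2-methylpropanoate | CCOC(=O)C(C)(C)Oc1cc(OCOC)c(CC=C(C)C)c(-c2cc3ccc(OCOC)cc3o2)c1C=O | intermediate
15 | 2-{2-(hydroxymethyl)-5-(methoxymethoxy)-3-[6-(methoxymethoxy)-1-benzofuran-2-yl]-4-(3-methylbut-2-en-1-yl)phenoxy}-2-methylpropan-1-ol | OCC(C)(C)Oc1cc(OCOC)c(CC=C(C)C)c(-c2cc3ccc(OCOC)cc3o2)c1CO | intermediate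
16 | 2-{2-formyl-5-(methoxymethoxy)-3-[6-(methoxymethoxy)-1-benzofuran-2-yl]-4-(3-methylbut-2-en-1-yl)phenoxy}-2-methylpropanal | O=CC(C)(C)Oc1cc(OCOC)c(CC=C(C)C)c(-c2cc3ccc(OCOC)cc3o2)c1C=O | intermediate
17 | titanium pinacolate: titanium-bound cis-3,4-diolate of the 7-(methoxymethoxy)-5-[6-(methoxymethoxy)-1-benzofuran-2-yl]-2,2-dimethyl-6-prenylchroman-3,4-diol, expected mainly cis, racemic; drawn as the free cis-diol, one enantiomer | CC(C)=CCc1c(OCOC)cc2c(c1-c1cc3ccc(OCOC)cc3o1)[C@@H](O)[C@@H](O)C(C)(C)O2 | intermediate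
18 | 6-(methoxymethoxy)-2-[7-(methoxymethoxy)-2,2-dimethyl-6-(3-methylbut-2-en-1-yl)-2H-chromen-5-yl]-1-benzofuran | CC(C)=CCc1c(OCOC)cc2c(c1-c1cc3ccc(OCOC)cc3o1)C=CC(C)(C)O2 | intermediate
19 | cathafuran C, 2-[7-hydroxy-2,2-dimethyl-6-(3-methylbut-2-en-1-yl)-2H-chromen-5-yl]-1-benzofuran-6-ol | CC(C)=CCc1c(O)cc2c(c1-c1cc3ccc(O)cc3o1)C=CC(C)(C)O2 | target

**Step count**
Total: 11 steps. Longest linear sequence: 9 steps (steps 1, 2, 3, 4, 7, 8, 9, 10, 11); steps 5 and 6 make boronate 13 in parallel.

**Steps most likely to fail**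

Step 10. The coupling may stop at the pinacolate or reduce one formyl group to the carbinol; intermolecular coupling may give oligomers; the aryloxy group next to the aliphatic ketyl may be expelled reductively; the Lewis-acidic chlorides may strip the MOM acetals. The fallback sets out from 16 and comes back at 18. Double Wittig methylenation of 16 (Ph3P=CH2 from methyltriphenylphosphonium bromide and KOtBu, THF, 0 °C) should give 2-{2-ethenyl-5-(methoxymethoxy)-3-[(2-methylbut-3-en-2-yl)oxy]-6-(3-methylbut-2-en-1-yl)phenyl}-6-(methoxymethoxy)-1-benzofuran F1. Ring-closing olefin metathesis of F1 with second-generation Grubbs catalyst RuCl2(=CHPh)(PCy3)(H2IMes) in CH2Cl2 at 40 °C should close the same C3=C4 bond with loss of ethene and give 18; the trisubstituted prenyl alkene is expected to stay out of the metathesis.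

Step 3. Substitution at the tertiary carbon by a hydrogen-bonded, ortho-flanked phenoxide may be outrun by dehydrobromination of 6, and the wrong chelated hydroxyl may be alkylated. The fallback sets out from 5 and comes back at 18; it replaces the ester by an alkene handle, so steps 8 and 9 fall away and the ring is closed by metathesis instead of carbonyl coupling. Copper-catalysed propargylation of 5 with 3-chloro-3-methylbut-1-yne (CuCl2 cat., DBU, MeCN, 0 °C), which is little sensitive to hindrance, should give 2-hydroxy-4-(methoxymethoxy)-6-[(2-methylbut-3-yn-2-yl)oxy]-3-(3-methylbut-2-en-1-yl)benzaldehyde F2. Lindlar semi-hydrogenation (H2, Pd on CaCO3 poisoned with Pb(OAc)2, quinoline, EtOAc, rt) should give 2-hydroxy-4-(methoxymethoxy)-6-[(2-methylbut-3-en-2-yl)oxy]-3-(3-methylbut-2-en-1-yl)benzaldehyde F3. Triflation (8, pyridine, CH2Cl2, 0 °C) should give 2-formyl-5-(methoxymethoxy)-3-[(2-methylbut-3-en-2-yl)oxy]-6-(3-methylbut-2-en-1-yl)phenyl trifluoromethanesulfonate F4. Suzuki coupling of F4 with 13 under the conditions of step 7 should give 4-(methoxymethoxy)-2-[6-(methoxymethoxy)-1-benzofuran-2-yl]-6-[(2-methylbut-3-en-2-yl)oxy]-3-(3-methylbut-2-en-1-yl)benzaldehyde F5. Wittig methylenation of F5 should give the diene F1 described above, and ring-closing metathesis as in the first fallback gives 18. All of this is kept below 60 °C so that the tertiary allyl ether does not undergo Claisen rearrangement.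

Step 7. Protodeboronation of 13 and hydrolytic S–O cleavage of the triflate may outrun transmetalation at the di-ortho-substituted arylpalladium. The fallback sets out from 9 and comes back at 14; it builds the furan ring on ring A instead of coupling a finished benzofuran. Sonogashira coupling of 9 with ethynyltrimethylsilane (PdCl2(PPh3)2, CuI, Et3N, DMF, 60 °C) should give ethyl 2-{2-formyl-5-(methoxymethoxy)-4-(3-methylbut-2-en-1-yl)-3-[(trimethylsilyl)ethynyl]phenoxy}-2-methylpropanoate F6. Desilylation (K2CO3 cat., EtOH, rt) should give ethyl 2-[3-ethynyl-2-formyl-5-(methoxymethoxy)-4-(3-methylbut-2-en-1-yl)phenoxy]-2-methylpropanoate F7. Sonogashira coupling of F7 with 4-iodobenzene-1,3-diol (same catalysts, Et3N, DMF, 60 °C), followed in the same flask by 5-endo-dig addition of the ortho hydroxyl to the alkyne, should give ethyl 2-{2-formyl-3-(6-hydroxy-1-benzofuran-2-yl)-5-(methoxymethoxy)-4-(3-methylbut-2-en-1-yl)phenoxy}-2-methylpropanoate F8. MOM protection of F8 with 4 (K2CO3, acetone) gives 14.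

**Further compounds**
F1 | step 10 | 2-{2-ethenyl-5-(methoxymethoxy)-3-[(2-methylbut-3-en-2-yl)oxy]-6-(3-methylbut-2-en-1-yl)phenyl}-6-(methoxymethoxy)-1-benzofuran | C=CC(C)(C)Oc1cc(OCOC)c(CC=C(C)C)c(-c2cc3ccc(OCOC)cc3o2)c1C=C
F2 | step 3 | 2-hydroxy-4-(methoxymethoxy)-6-[(2-methylbut-3-yn-2-yl)oxy]-3-(3-methylbut-2-en-1-yl)benzaldehyde | C#CC(C)(C)Oc1cc(OCOC)c(CC=C(C)C)c(O)c1C=O
F3 | step 3 | 2-hydroxy-4-(methoxymethoxy)-6-[(2-methylbut-3-en-2-yl)oxy]-3-(3-methylbut-2-en-1-yl)benzaldehyde | C=CC(C)(C)Oc1cc(OCOC)c(CC=C(C)C)c(O)c1C=O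
F4 | step 3 | 2-formyl-5-(methoxymethoxy)-3-[(2-methylbut-3-en-2-yl)oxy]-6-(3-methylbut-2-en-1-yl)phenyl trifluoromethanesulfonate | C=CC(C)(C)Oc1cc(OCOC)c(CC=C(C)C)c(OS(=O)(=O)C(F)(F)F)c1C=O
F5 | step 3 | 4-(methoxymethoxy)-2-[6-(methoxymethoxy)-1-benzofuran-2-yl]-6-[(2-methylbut-3-en-2-yl)oxy]-3-(3-methylbut-2-en-1-yl)benzaldehyde | C=CC(C)(C)Oc1cc(OCOC)c(CC=C(C)C)c(-c2cc3ccc(OCOC)cc3o2)c1C=O
F6 | step 7 | ethyl 2-{2-formyl-5-(methoxymethoxy)-4-(3-methylbut-2-en-1-yl)-3-[(trimethylsilyl)ethynyl]phenoxy}-2-methylpropanoate | CCOC(=O)C(C)(C)Oc1cc(OCOC)c(CC=C(C)C)c(C#C[Si](C)(C)C)c1C=O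
F7 | step 7 | ethyl 2-[3-ethynyl-2-formyl-5-(methoxymethoxy)-4-(3-methylbut-2-en-1-yl)phenoxy]-2-methylpropanoate | CCOC(=O)C(C)(C)Oc1cc(OCOC)c(CC=C(C)C)c(C#C)c1C=O
F8 | step 7 | ethyl 2-{2-formyl-3-(6-hydroxy-1-benzofuran-2-yl)-5-(methoxymethoxy)-4-(3-methylbut-2-en-1-yl)phenoxy}-2-methylpropanoate | CCOC(=O)C(C)(C)Oc1cc(OCOC)c(CC=C(C)C)c(-c2cc3ccc(O)cc3o2)c1C=O
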